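**Retrosynthetic overview**
1. Target 21 ⇐ octabenzyl ether 20 (global hydrogenolysis). Each C3 carbinol comes from a flavan-3-one by LiBH(s-Bu)3 reduction (cis); the unit 1 carbinol is then inverted to trans (Mitsunobu).
2. Each flavan-3-one ⇐ 2-aryl-3-nitro-2H-chromene by reductive Nef; the nitro carbon is the masked C3 carbonyl.
3. Key disconnection, used twice: C3–C4 and O1–C2 are made in one asymmetric oxa-Michael/Henry domino between a ring A salicylaldehyde and a ring B β-nitrostyrene. The nitronate acts as a C3 acyl-anion equivalent attacking the aldehyde carbon C4.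
4. Ring order: diaryl ether core first (two SNAr steps on 2,4,6-trifluorobenzonitrile), then ring C of unit 1 (core as nitrostyrene), then ring C of unit 2 (core nitrile unveiled as salicylaldehyde).
5. Starting materials: 3,4,5-tris(benzyloxy)benzaldehyde, 2,4,6-trifluorobenzonitrile, 2,4,6-trihydroxybenzaldehyde, nitromethane.

Assumption: the (S)-amine catalyst is taken to give the 2R chromene in steps 6 and 13 (checked on compound 10); if it gives 2S, the (R)-amine is used instead.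

Unit 1 is the 2,3-trans (2R,3S) flavan; unit 2 is the 2,3-cis (2R,3R) flavan whose ring A carries the ether oxygen.

**Step 1**
Reactants: 1 3,4,5-tris(benzyloxy)benzaldehyde
Product: 2 3,5-bis(benzyloxy)-4-hydroxybenzaldehyde
Conditions: MgBr2·OEt2 (1.5 equiv), PhMe–Et2O, 70 °C; 1 M HCl work-up
Reagents that add atoms: none
Why: Lewis-acid ether cleavage in which the crowded central benzyloxy group (twisted out of plane, chelating magnesium together with a neighbouring ether oxygen, para to CHO) is removed selectively by bromide.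

**Step 2**
Reactants: 2 3,5-bis(benzyloxy)-4-hydroxybenzaldehyde; 3 2,4,6-trifluorobenzonitrile
Product: 4 4-[2,6-bis(benzyloxy)-4-formylphenoxy]-2,6-difluorobenzonitrile
Conditions: K2CO3, DMF, 40 °C
Reagents that add atoms: none
Why: SNAr in which the bulky 2,6-disubstituted phenoxide takes the fluorine para to the nitrile, the usual site for aryloxides on 2,4-difluorobenzonitriles in dipolar aprotic solvent.

**Step 3**
Reactants: 4 4-[2,6-bis(benzyloxy)-4-formylphenoxy]-2,6-difluorobenzonitrile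
Product: 5 2,6-bis(benzyloxy)-4-[2,6-bis(benzyloxy)-4-formylphenoxy]benzonitrile
Conditions: BnOH (2.3 equiv), Cs2CO3, DMF, 60 °C
Reagents that add atoms: benzyl alcohol OCc1ccccc1
Why: double SNAr of the two fluorines ortho to the nitrile by benzyl alkoxide, run with a carbonate base so that the non-enolisable aldehyde is left alone.

**Step 4**
Reactants: 5 2,6-bis(benzyloxy)-4-[2,6-bis(benzyloxy)-4-formylphenoxy]benzonitrile
Product: 6 2,6-bis(benzyloxy)-4-{2,6-bis(benzyloxy)-4-[(E)-2-nitroethenyl]phenoxy}benzonitrile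
Conditions: MeNO2, NH4OAc, AcOH, 90 °C
Reagents that add atoms: nitromethane C[N+](=O)[O-]
Why: Henry (nitroaldol) condensation with dehydration at the only aldehyde present, giving the thermodynamically favoured E nitroalkene.

**Step 5**
Reactants: 7 2,4,6-trihydroxybenzaldehyde
Product: 8 4,6-bis(benzyloxy)-2-hydroxybenzaldehyde
Conditions: BnBr (2.05 equiv), K2CO3, DMF, 0 °C to rt
Reagents that add atoms: benzyl bromide BrCc1ccccc1
Why: Williamson etherification that stops at the dibenzyl ether because the last hydroxyl is hydrogen-bonded to the aldehyde and is the least nucleophilic.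

**Step 6 (key step, unit 1)**
Reactants: 6 2,6-bis(benzyloxy)-4-{2,6-bis(benzyloxy)-4-[(E)-2-nitroethenyl]phenoxy}benzonitrile; 8 4,6-bis(benzyloxy)-2-hydroxybenzaldehyde
Product: 10 (2R)-2-{3,5-bis(benzyloxy)-4-[3,5-bis(benzyloxy)-4-cyanophenoxy]phenyl}-5,7-bis(benzyloxy)-3-nitro-2H-chromene, via oxa-Michael adduct 9 (not isolated)
Conditions: (S)-2-{[(1-methylimidazol-2-yl)sulfanyl]methyl}pyrrolidine (20 mol%), 2-hydroxybenzoic acid (20 mol%), DMSO, rt, 72 h; recrystallise to raise ee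
Reagents that add atoms: none
Why: asymmetric domino oxa-Michael/Henry/dehydration in which the phenol adds to the nitroalkene and the resulting nitronate (a masked C3 acyl anion) attacks the iminium-activated aldehyde carbon C4, closing ring C while the chiral amine fixes C2 as R in the oxa-Michael step; this is known for simpler salicylaldehydes and is stretched here to a 4,6-dialkoxy case.

**Step 7**
Reactants: 10 (2R)-2-{3,5-bis(benzyloxy)-4-[3,5-bis(benzyloxy)-4-cyanophenoxy]phenyl}-5,7-bis(benzyloxy)-3-nitro-2H-chromene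
Product: 11 (2R)-2-{3,5-bis(benzyloxy)-4-[3,5-bis(benzyloxy)-4-cyanophenoxy]phenyl}-5,7-bis(benzyloxy)chroman-3-one
Conditions: aq. TiCl3 (7 equiv), NH4OAc buffer (pH 5–6), THF, 0 °C to rt
Reagents that add atoms: water O
Why: reductive Nef reaction of a conjugated nitroalkene (oxime, then imine, then hydrolysis) that unmasks the C3 carbonyl and leaves C4 as CH2, buffered and cold so that C2 does not epimerise.

**Step 8**
Reactants: 11 (2R)-2-{3,5-bis(benzyloxy)-4-[3,5-bis(benzyloxy)-4-cyanophenoxy]phenyl}-5,7-bis(benzyloxy)chroman-3-one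
Product: 12 2,6-bis(benzyloxy)-4-{2,6-bis(benzyloxy)-4-[(2R,3R)-5,7-bis(benzyloxy)-3-hydroxychroman-2-yl]phenoxy}benzonitrile
Conditions: LiBH(s-Bu)3 (1.5 equiv), LiBr, THF, −78 °C; H2O quench
Reagents that add atoms: none
Why: substrate-controlled ketone reduction in which the bulky hydride attacks the face away from the C2 aryl group and gives the 2,3-cis (3R) alcohol, as in the established catechin-to-epicatechin sequence.

**Step 9**
Reactants: 12 2,6-bis(benzyloxy)-4-{2,6-bis(benzyloxy)-4-[(2R,3R)-5,7-bis(benzyloxy)-3-hydroxychroman-2-yl]phenoxy}benzonitrile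
Product: 13 (2R,3S)-2-{3,5-bis(benzyloxy)-4-[3,5-bis(benzyloxy)-4-cyanophenoxy]phenyl}-5,7-bis(benzyloxy)chroman-3-yl chloroacetate
Conditions: ClCH2CO2H, PPh3, DIAD, PhMe, 0 °C to rt
Reagents that add atoms: chloroacetic acid OC(=O)CCl
Why: Mitsunobu esterification in which the axial C3 oxyphosphonium group is displaced from the equatorial side by the acidic carboxylate, inverting C3 to S (2,3-trans).

**Step 10**
Reactants: 13 (2R,3S)-2-{3,5-bis(benzyloxy)-4-[3,5-bis(benzyloxy)-4-cyanophenoxy]phenyl}-5,7-bis(benzyloxy)chroman-3-yl chloroacetate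
Product: 14 2,6-bis(benzyloxy)-4-{2,6-bis(benzyloxy)-4-[(2R,3S)-5,7-bis(benzyloxy)-3-hydroxychroman-2-yl]phenoxy}benzaldehyde
Conditions: i-Bu2AlH (5 equiv), CH2Cl2, −78 to 0 °C; cold 1 M HCl work-up
Reagents that add atoms: water O
Why: hydride reduction that stops the hindered nitrile at the aluminium imide (hydrolysed to the aldehyde on work-up) and at the same time cleaves the chloroacetate reductively to free the trans 3-OH.

**Step 11**
Reactants: 14 2,6-bis(benzyloxy)-4-{2,6-bis(benzyloxy)-4-[(2R,3S)-5,7-bis(benzyloxy)-3-hydroxychroman-2-yl]phenoxy}benzaldehyde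
Product: 15 2-(benzyloxy)-4-{2,6-bis(benzyloxy)-4-[(2R,3S)-5,7-bis(benzyloxy)-3-hydroxychroman-2-yl]phenoxy}-6-hydroxybenzaldehyde
Conditions: MgBr2·OEt2 (3 equiv), PhMe–Et2O, rt to 50 °C; 1 M HCl work-up
Reagents that add atoms: none
Why: chelation-controlled debenzylation of an ether ortho to a carbonyl, which stops after one group because the resulting magnesium phenoxide chelate deactivates the aldehyde.

**Step 12**
Reactants: 1 3,4,5-tris(benzyloxy)benzaldehyde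
Product: 16 (E)-1,2,3-tris(benzyloxy)-5-(2-nitroethenyl)benzene
Conditions: MeNO2, NH4OAc, AcOH, 100 °C
Reagents that add atoms: nitromethane C[N+](=O)[O-]
Why: Henry condensation with dehydration giving the E nitrostyrene.

**Step 13 (key step, unit 2)**
Reactants: 15 2-(benzyloxy)-4-{2,6-bis(benzyloxy)-4-[(2R,3S)-5,7-bis(benzyloxy)-3-hydroxychroman-2-yl]phenoxy}-6-hydroxybenzaldehyde; 16 (E)-1,2,3-tris(benzyloxy)-5-(2-nitroethenyl)benzene
Product: 18 (2R,3S)-5,7-bis(benzyloxy)-2-[3,5-bis(benzyloxy)-4-({(2R)-5-(benzyloxy)-3-nitro-2-[3,4,5-tris(benzyloxy)phenyl]-2H-chromen-7-yl}oxy)phenyl]chroman-3-ol, via oxa-Michael adduct 17 (not isolated)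
Conditions: (S)-2-{[(1-methylimidazol-2-yl)sulfanyl]methyl}pyrrolidine (20 mol%), 2-hydroxybenzoic acid (20 mol%), DMSO, rt, 72 h
Reagents that add atoms: none
Why: the same asymmetric domino oxa-Michael/Henry/dehydration, now with the core as the salicylaldehyde, so that the nitronate carbon C3 bonds to the former aldehyde carbon C4 and the catalyst sets C2 of unit 2 as R (the free secondary alcohol of unit 1 is a spectator).

**Step 14**
Reactants: 18 (2R,3S)-5,7-bis(benzyloxy)-2-[3,5-bis(benzyloxy)-4-({(2R)-5-(benzyloxy)-3-nitro-2-[3,4,5-tris(benzyloxy)phenyl]-2H-chromen-7-yl}oxy)phenyl]chroman-3-ol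
Product: 19 (2R)-5-(benzyloxy)-7-{2,6-bis(benzyloxy)-4-[(2R,3S)-5,7-bis(benzyloxy)-3-hydroxychroman-2-yl]phenoxy}-2-[3,4,5-tris(benzyloxy)phenyl]chroman-3-one
Conditions: aq. TiCl3 (7 equiv), NH4OAc buffer (pH 5–6), THF, 0 °C to rt
Reagents that add atoms: water O
Why: reductive Nef reaction of the nitroalkene as in step 7, giving the unit 2 flavan-3-one with C2 untouched.

**Step 15**
Reactants: 19 (2R)-5-(benzyloxy)-7-{2,6-bis(benzyloxy)-4-[(2R,3S)-5,7-bis(benzyloxy)-3-hydroxychroman-2-yl]phenoxy}-2-[3,4,5-tris(benzyloxy)phenyl]chroman-3-one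
Product: 20 (2R,3S)-5,7-bis(benzyloxy)-2-[3,5-bis(benzyloxy)-4-({(2R,3R)-5-(benzyloxy)-3-hydroxy-2-[3,4,5-tris(benzyloxy)phenyl]chroman-7-yl}oxy)phenyl]chroman-3-ol
Conditions: LiBH(s-Bu)3 (3 equiv), LiBr, THF, −78 °C; H2O quench
Reagents that add atoms: none
Why: bulky-hydride ketone reduction anti to the C2 aryl group giving the 2,3-cis (3R) alcohol of unit 2, the extra hydride only deprotonating the unit 1 alcohol.

**Step 16**
Reactants: 20 (2R,3S)-5,7-bis(benzyloxy)-2-[3,5-bis(benzyloxy)-4-({(2R,3R)-5-(benzyloxy)-3-hydroxy-2-[3,4,5-tris(benzyloxy)phenyl]chroman-7-yl}oxy)phenyl]chroman-3-ol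
Product: 21 CNP0298095.1, (2R,3S)-2-[3,5-dihydroxy-4-({(2R,3R)-3,5-dihydroxy-2-(3,4,5-trihydroxyphenyl)chroman-7-yl}oxy)phenyl]chroman-3,5,7-triol
Conditions: H2 (1 atm), Pd(OH)2/C, THF–MeOH, rt; degassed solvents, Sephadex LH-20
Reagents that add atoms: none
Why: global hydrogenolysis of the eight benzyl ethers under neutral conditions, which is standard for catechins and leaves the C2–O bonds and the diaryl ether intact.

**Compound list**
1 | 3,4,5-tris(benzyloxy)benzaldehyde | O=Cc1cc(OCc2ccccc2)c(OCc2ccccc2)c(OCc2ccccc2)c1 | starting material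
2 | 3,5-bis(benzyloxy)-4-hydroxybenzaldehyde | O=Cc1cc(OCc2ccccc2)c(O)c(OCc2ccccc2)c1 | intermediate
3 | 2,4,6-trifluorobenzonitrile | N#Cc1c(F)cc(F)cc1F | starting material
4 | 4-[2,6-bis(benzyloxy)-4-formylphenoxy]-2,6-difluorobenzonitrile | O=Cc1cc(OCc2ccccc2)c(Oc2cc(F)c(C#N)c(F)c2)c(OCc2ccccc2)c1 | intermediate
5 | 2,6-bis(benzyloxy)-4-[2,6-bis(benzyloxy)-4-formylphenoxy]benzonitrile | O=Cc1cc(OCc2ccccc2)c(Oc2cc(OCc3ccccc3)c(C#N)c(OCc3ccccc3)c2)c(OCc2ccccc2)c1 | intermediate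
6 | 2,6-bis(benzyloxy)-4-{2,6-bis(benzyloxy)-4-[(E)-2-nitroethenyl]phenoxy}benzonitrile | [O-][N+](=O)/C=C/c1cc(OCc2ccccc2)c(Oc2cc(OCc3ccccc3)c(C#N)c(OCc3ccccc3)c2)c(OCc2ccccc2)c1 | intermediate
7 | 2,4,6-trihydroxybenzaldehyde | O=Cc1c(O)cc(O)cc1O | starting material
8 | 4,6-bis(benzyloxy)-2-hydroxybenzaldehyde | O=Cc1c(O)cc(OCc2ccccc2)cc1OCc1ccccc1 | intermediate
9 | oxa-Michael adduct: 2,6-bis(benzyloxy)-4-{2,6-bis(benzyloxy)-4-[(1R)-1-(3,5-bis(benzyloxy)-2-formylphenoxy)-2-nitroethyl]phenoxy}benzonitrile | O=Cc1c(OCc2ccccc2)cc(OCc2ccccc2)cc1O[C@@H](C[N+](=O)[O-])c1cc(OCc2ccccc2)c(Oc2cc(OCc3ccccc3)c(C#N)c(OCc3ccccc3)c2)c(OCc2ccccc2)c1 | intermediate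
10 | (2R)-2-{3,5-bis(benzyloxy)-4-[3,5-bis(benzyloxy)-4-cyanophenoxy]phenyl}-5,7-bis(benzyloxy)-3-nitro-2H-chromene | [O-][N+](=O)C1=Cc2c(OCc3ccccc3)cc(OCc3ccccc3)cc2O[C@@H]1c1cc(OCc2ccccc2)c(Oc2cc(OCc3ccccc3)c(C#N)c(OCc3ccccc3)c2)c(OCc2ccccc2)c1 | intermediate
11 | (2R)-2-{3,5-bis(benzyloxy)-4-[3,5-bis(benzyloxy)-4-cyanophenoxy]phenyl}-5,7-bis(benzyloxy)chroman-3-one | O=C1Cc2c(OCc3ccccc3)cc(OCc3ccccc3)cc2O[C@@H]1c1cc(OCc2ccccc2)c(Oc2cc(OCc3ccccc3)c(C#N)c(OCc3ccccc3)c2)c(OCc2ccccc2)c1 | intermediate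
12 | 2,6-bis(benzyloxy)-4-{2,6-bis(benzyloxy)-4-[(2R,3R)-5,7-bis(benzyloxy)-3-hydroxychroman-2-yl]phenoxy}benzonitrile | c1ccccc1COc1cc(OCc2ccccc2)c2c(c1)O[C@H](c1cc(OCc3ccccc3)c(Oc3cc(OCc4ccccc4)c(C#N)c(OCc4ccccc4)c3)c(OCc3ccccc3)c1)[C@H](O)C2 | intermediate
13 | (2R,3S)-2-{3,5-bis(benzyloxy)-4-[3,5-bis(benzyloxy)-4-cyanophenoxy]phenyl}-5,7-bis(benzyloxy)chroman-3-yl chloroacetate | c1ccccc1COc1cc(OCc2ccccc2)c2c(c1)O[C@H](c1cc(OCc3ccccc3)c(Oc3cc(OCc4ccccc4)c(C#N)c(OCc4ccccc4)c3)c(OCc3ccccc3)c1)[C@@H](OC(=O)CCl)C2 | intermediate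
14 | 2,6-bis(benzyloxy)-4-{2,6-bis(benzyloxy)-4-[(2R,3S)-5,7-bis(benzyloxy)-3-hydroxychroman-2-yl]phenoxy}benzaldehyde | c1ccccc1COc1cc(OCc2ccccc2)c2c(c1)O[C@H](c1cc(OCc3ccccc3)c(Oc3cc(OCc4ccccc4)c(C=O)c(OCc4ccccc4)c3)c(OCc3ccccc3)c1)[C@@H](O)C2 | intermediate
15 | 2-(benzyloxy)-4-{2,6-bis(benzyloxy)-4-[(2R,3S)-5,7-bis(benzyloxy)-3-hydroxychroman-2-yl]phenoxy}-6-hydroxybenzaldehyde | c1ccccc1COc1cc(OCc2ccccc2)c2c(c1)O[C@H](c1cc(OCc3ccccc3)c(Oc3cc(O)c(C=O)c(OCc4ccccc4)c3)c(OCc3ccccc3)c1)[C@@H](O)C2 | intermediate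
16 | (E)-1,2,3-tris(benzyloxy)-5-(2-nitroethenyl)benzene | [O-][N+](=O)/C=C/c1cc(OCc2ccccc2)c(OCc2ccccc2)c(OCc2ccccc2)c1 | intermediate
17 | oxa-Michael adduct: 2-(benzyloxy)-4-{2,6-bis(benzyloxy)-4-[(2R,3S)-5,7-bis(benzyloxy)-3-hydroxychroman-2-yl]phenoxy}-6-{(1R)-2-nitro-1-[3,4,5-tris(benzyloxy)phenyl]ethoxy}benzaldehyde | c1ccccc1COc1cc(OCc2ccccc2)c2c(c1)O[C@H](c1cc(OCc3ccccc3)c(Oc3cc(O[C@@H](C[N+](=O)[O-])c5cc(OCc6ccccc6)c(OCc6ccccc6)c(OCc6ccccc6)c5)c(C=O)c(OCc4ccccc4)c3)c(OCc3ccccc3)c1)[C@@H](O)C2 | intermediate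
18 | (2R,3S)-5,7-bis(benzyloxy)-2-[3,5-bis(benzyloxy)-4-({(2R)-5-(benzyloxy)-3-nitro-2-[3,4,5-tris(benzyloxy)phenyl]-2H-chromen-7-yl}oxy)phenyl]chroman-3-ol | c1ccccc1COc1cc(OCc2ccccc2)c2c(c1)O[C@H](c1cc(OCc3ccccc3)c(Oc3cc4O[C@H](c5cc(OCc6ccccc6)c(OCc6ccccc6)c(OCc6ccccc6)c5)C([N+](=O)[O-])=Cc4c(OCc4ccccc4)c3)c(OCc3ccccc3)c1)[C@@H](O)C2 | intermediate
19 | (2R)-5-(benzyloxy)-7-{2,6-bis(benzyloxy)-4-[(2R,3S)-5,7-bis(benzyloxy)-3-hydroxychroman-2-yl]phenoxy}-2-[3,4,5-tris(benzyloxy)phenyl]chroman-3-one | c1ccccc1COc1cc(OCc2ccccc2)c2c(c1)O[C@H](c1cc(OCc3ccccc3)c(Oc3cc4O[C@H](c5cc(OCc6ccccc6)c(OCc6ccccc6)c(OCc6ccccc6)c5)C(=O)Cc4c(OCc4ccccc4)c3)c(OCc3ccccc3)c1)[C@@H](O)C2 | intermediate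
20 | (2R,3S)-5,7-bis(benzyloxy)-2-[3,5-bis(benzyloxy)-4-({(2R,3R)-5-(benzyloxy)-3-hydroxy-2-[3,4,5-tris(benzyloxy)phenyl]chroman-7-yl}oxy)phenyl]chroman-3-ol | c1ccccc1COc1cc(OCc2ccccc2)c2c(c1)O[C@H](c1cc(OCc3ccccc3)c(Oc3cc4O[C@H](c5cc(OCc6ccccc6)c(OCc6ccccc6)c(OCc6ccccc6)c5)[C@H](O)Cc4c(OCc4ccccc4)c3)c(OCc3ccccc3)c1)[C@@H](O)C2 | intermediate
21 | CNP0298095.1 | Oc1cc(O)c2c(c1)O[C@H](c1cc(O)c(Oc3cc(O)c4c(c3)O[C@H](c3cc(O)c(O)c(O)c3)[C@H](O)C4)c(O)c1)[C@@H](O)C2 | target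

**Totals**
Total steps: 16. Longest linear sequence: 14 (steps 1–4, 6–11, 13–16); steps 5 and 12 are side branches.

**Three steps most likely to fail**

Step 6 (the same concern holds for step 13). The 4,6-dialkoxysalicylaldehyde is hindered and electron-rich, so the domino reaction may be slow or poorly enantioselective. Fallback: set the stereocentres later by dynamic kinetic resolution. From 6 and 8, 1,4-diazabicyclo[2.2.2]octane (MeCN, 50 °C) gives the racemic nitrochromene F1. TiCl3 as in step 7 gives the racemic flavan-3-one F2, whose C2 epimerises through the enol. Asymmetric transfer hydrogenation (RuCl(p-cymene)[(R,R)-TsDPEN] or its antipode, HCO2H–Et3N) then reduces one enantiomer selectively to the cis alcohol and returns to the route at 12.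

Step 7 (and step 14). Over-reduction to the amine or epimerisation of C2 through imine/enamine intermediates is possible. Fallback: switch from a reductive to an oxidative Nef. From 10, NaBH4 (THF–MeOH, 0 °C) adds hydride at C4 to give the (2R)-3-nitroflavan F3. Its nitronate (KOt-Bu, THF, −78 °C) is oxidised with dimethyldioxirane to the ketone, returning at 11.

Step 9. The axial oxyphosphonium group can eliminate instead of being displaced. Fallback: make the trans alcohol by hydroboration instead of substitution. From 12, methyl N-(triethylammoniosulfonyl)carbamate (PhMe, 50 °C) effects syn-dehydration; only a C4 hydrogen is syn to the axial hydroxyl, so the flav-3-ene F4 forms. BH3·THF (0 °C) then NaOH/H2O2 adds anti to the aryl group, with boron at C3, giving the trans alcohol F5. i-Bu2AlH as in step 10 converts the nitrile of F5 to the aldehyde and returns at 14.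

**Further compounds**
F1 | step 6 | racemic 2-{3,5-bis(benzyloxy)-4-[3,5-bis(benzyloxy)-4-cyanophenoxy]phenyl}-5,7-bis(benzyloxy)-3-nitro-2H-chromene | [O-][N+](=O)C1=Cc2c(OCc3ccccc3)cc(OCc3ccccc3)cc2OC1c1cc(OCc2ccccc2)c(Oc2cc(OCc3ccccc3)c(C#N)c(OCc3ccccc3)c2)c(OCc2ccccc2)c1
F2 | step 6 | racemic 2-{3,5-bis(benzyloxy)-4-[3,5-bis(benzyloxy)-4-cyanophenoxy]phenyl}-5,7-bis(benzyloxy)chroman-3-one | O=C1Cc2c(OCc3ccccc3)cc(OCc3ccccc3)cc2OC1c1cc(OCc2ccccc2)c(Oc2cc(OCc3ccccc3)c(C#N)c(OCc3ccccc3)c2)c(OCc2ccccc2)c1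
F3 | step 7 | (2R)-2-{3,5-bis(benzyloxy)-4-[3,5-bis(benzyloxy)-4-cyanophenoxy]phenyl}-5,7-bis(benzyloxy)-3-nitrochroman (C3 epimers, mainly trans) | [O-][N+](=O)C1Cc2c(OCc3ccccc3)cc(OCc3ccccc3)cc2O[C@@H]1c1cc(OCc2ccccc2)c(Oc2cc(OCc3ccccc3)c(C#N)c(OCc3ccccc3)c2)c(OCc2ccccc2)c1
F4 | step 9 | (2S)-2-{3,5-bis(benzyloxy)-4-[3,5-bis(benzyloxy)-4-cyanophenoxy]phenyl}-5,7-bis(benzyloxy)-2H-chromene (same spatial arrangement at C2 as in 12; only the descriptor changes) | C1=Cc2c(OCc3ccccc3)cc(OCc3ccccc3)cc2O[C@@H]1c1cc(OCc2ccccc2)c(Oc2cc(OCc3ccccc3)c(C#N)c(OCc3ccccc3)c2)c(OCc2ccccc2)c1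
F5 | step 9 | 2,6-bis(benzyloxy)-4-{2,6-bis(benzyloxy)-4-[(2R,3S)-5,7-bis(benzyloxy)-3-hydroxychroman-2-yl]phenoxy}benzonitrile | c1ccccc1COc1cc(OCc2ccccc2)c2c(c1)O[C@H](c1cc(OCc3ccccc3)c(Oc3cc(OCc4ccccc4)c(C#N)c(OCc4ccccc4)c3)c(OCc3ccccc3)c1)[C@@H](O)C2
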